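The data were computed on assumed constants, and the scatter is random.

Decide first how much J each reacted Q costs, then reckon every flask from that price.

the same everywhere: Q 0.40 M
- midnight: J 1.6 equiv; D 0.020 M; run made earlier
- grey: J 1.80 equiv; D 0.0200 M; time 2.5 d
- teal: J 2.30 equiv; D 0.0200 M; time 2.5 d
- ochre: J 3.00 equiv; D 0.0200 M; time 2.5 d

midnight run (percent of the Q charged)

| time / h | Q / % | E / % |
|---|---|---|
| 3.00 | 92 | 7 |
| 8.00 | 78 | 25 |
| 20.0 | 55 | 39 |
| 40.0 | 46 | 60 |

(standard deviation of a reading: 2 percentage points)



- part of the Q that has reacted at the end, grey
- part of the Q that has reacted at the end, teal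
- part of the Q that has reacted at the end, ochre
- what raising the equivalents of J from its lowest to its highest value here does to the part of the Q that has reacted (changes below 5 percentage points count as none) (no change / it falls / it rises)

1. Read the rate constant k (rate per Q per J) from the start of the midnight run. Freeze J at its charge of 0.640 M. This is a rough step: J falls during this stretch, so the k read here is a low reading. Q is 78% at 8.00 h, which gives k = 0.0485 M⁻¹ h⁻¹.

2. Read k a second way, from the 20.0 h and 40.0 h readings, charging one J per Q. Q then loses 0.00893 h⁻¹. On average 0.198 M of Q has reacted, so J stands at 0.442 M and k comes to 0.0202 M⁻¹ h⁻¹.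

3. The two ways part: the second k is lower than the first. Suspect the second: its J is reckoned with a price of one J per Q, and the first k uses no price. Keep the first k and ask what J the late rate needs: 0.184 M. That is a price of 2.30 J per Q, a reading with scatter that rests on a low k. Take the nearest whole number, 2.

4. Now freeze the surplus S = J − 2Q, which stays constant at that price. For grey, S is −0.0800 M. It is 0.120 M for teal and 0.400 M for ochre. Grey's S is negative, so J is its limiting reagent, and my reckoning stops Q at a floor of 10.0% of the charge.

5. With S frozen, the ratio J/Q grows by exp(k·S·t). My reckoning gives 65.2% reacted for grey, 76.2% for teal and 86.9% for ochre.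

6. The forecast says 70%, 79% and 86%, and it rises: “Conversion rises with J in both pictures”. Mine is lower for grey and teal, and higher for ochre.

7. The flasks give 68.3%, 80.0% and 90.4%, and it rises. The forecast held.

    Q + J → X + E (k = 0.00102 M⁻¹ min⁻¹)
    J + D → G (k = 0.0553 M⁻¹ min⁻¹)
    J + X ⇌ Z, settled at all times (K = 100 M⁻¹)
    J + X ⇌ L, settled at all times (K = 1470 M⁻¹)

Grey has not come to rest: Q is 31.7% at 2.50 d, and at 25.0 d it is 10.9%, just above the floor of 10.0%, with J at 1.31% of its charge. Teal and ochre also move on, from 80.0% to 99.7% and from 90.4% to >99.9% reacted. A flask like ochre but with 0.750 equiv of J has a surplus of −0.500 M, so its floor is 62.5%. At 2.50 d it holds Q at 68.4%, with J at 9.9% of its charge.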